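Labdane numbering is used for every compound, acyclic ones included: decalin C1–C10 (ring A C1–C5, C10; ring B C5–C10), gem-dimethyl on C4, methyl groups on C8 and C10, tetrahydrofuran O, C9, C11, C12, C13, dihydrofuran C13, C14, C15, O, C16. α is the face opposite the C10 methyl group.

## Analysis of the target

The target 31 is a 9α,13:15,16-diepoxylabd-14-ene 6β-acetate: a trans-decalin whose C9 is the spiro atom of a tetrahydrofuran, and whose C13 is in turn the spiro atom of a 2,3-dihydrofuran. It has six stereocentres, (5S,6R,8R,9R,10S,13R). Five are contiguous in ring B: 5α-H and 10β-methyl (trans fusion), an axial 6β-acetoxy group syn-diaxial to the C10 and 4β methyl groups, an equatorial 8α-methyl group, and an axial 9α-oxygen with C11 equatorial. C13 is separated from this array by two methylene groups and has no nearby control element. C9 (tertiary ether) and C10 (all-carbon quaternary) are adjacent fully substituted carbons, and C4 is a further quaternary carbon next to C5. The cyclic enol ether is acid-labile, and because the C13–O9 bond is allylic to it, acid would ionise C13 and open the spiro ring toward a furan; the acetate rules out hydrides and organometallic reagents late in the route. The difficulty lies in building the crowded C9/C10 pair in the correct absolute sense, setting C13 without substrate help, and forming the enol ether last without acid. The strategy rests on ring B: oxygen sits on C6 and C9 in a 1,4 relationship across quaternary C10, which is the pattern left when a 2-aminodiene (C7=C8–C9(N)=C10) combines with a nitroalkene (C5=C6) whose nitro group later becomes the C6 oxygen.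

## Retrosynthetic reasoning

**Acetate and silyl ether (31 ⇐ 30 ⇐ 29).** The C6–O acetyl bond is cut first and the free 6β-alcohol 30 is traced to silyl ether 29. An ester would not survive the ylide and organolithium steps, so C6–O travels as a triethylsilyl ether and is acetylated last under basic conditions that the enol ether tolerates.

**Dihydrofuran (29 ⇐ 28).** The O–C15 bond is cut. Because C13 is quaternary, the C14=C15 enol ether is the cycloisomer of a homopropargylic alcohol in which C13 carries an ethynyl group (C14≡C15) and a hydroxymethyl group (C16). This avoids an acid-promoted lactol dehydration; the forward reaction only has to add the C16 hydroxyl across the alkyne in the endo sense.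

**Spiro tetrahydrofuran (28 ⇐ 27).** The O9–C13 bond is cut to give the 9α-alcohol and a 13,16-oxirane in 27. The forward step is a 5-exo opening at the tertiary oxirane carbon with inversion, so the oxirane configuration becomes that of C13. The two one-carbon arms on C13 must differ before the ring closes (ethynyl versus oxirane CH2); otherwise closure would leave two hydroxymethyl groups and C13 would no longer be a stereocentre.

**C13 stereocentre (27 ⇐ 26 ⇐ 25 ⇐ 24).** The alkyne comes from aldehyde 26 by one-carbon homologation (C15), the aldehyde from epoxy alcohol 25, and 25 from the 2-substituted allylic alcohol 24. C13 is too far from the ring for substrate control, so it is set by reagent-controlled epoxidation of an allylic alcohol.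

**Side chain (24 ⇐ 22 + 23, 22 ⇐ 21 ⇐ 20).** The C11–C12 bond is cut between spiro-oxirane 22 (electrophile at C11) and a four-carbon allyl nucleophile from 23. Direct addition of a side-chain organometallic to ketone 20 is not used, because attack anti to the axial C10 methyl group (from the α-face) would put carbon α and oxygen β, the wrong C9 epimer. Bringing C11 in as a methylene group (21) and then delivering oxygen from the same open α-face gives 9α-O with C11 β.

**C6 oxygen (20 ⇐ 19 ⇐ 18 ⇐ 16).** The silyl ether comes from 6β-alcohol 19, this from dione 18, and the dione from nitro ketone 16 by a Nef reaction. The reduction has to tell the two carbonyl groups apart and deliver hydride from the α-face; C9 is flanked by quaternary C10 and branched C8, and the β-face of C6 is blocked by two syn-axial methyl groups.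

**Key disconnection (16 ⇐ 13).** C5–C10 and C6–C7 are cut together, which opens both rings to the acyclic nitroalkene enone 13. No other pair of cuts in ring B gives the 1,4-dioxygen pattern, the quaternary C10, the trans fusion and a C6 oxygen equivalent in one operation. The forward reaction must control the absolute configuration of C10 and the ring fusion; the C10 stereocentre of 13 need not be controlled, since it becomes sp2 on the way.

**Nitroalkene and carbonyl adjustment (13 ⇐ 12 ⇐ 10 + 11, 10 ⇐ 9 ⇐ 8).** The nitroalkene comes from nitroaldol 12, made from aldehyde 10 and nitromethane 11 (C5–C6 bond). An ester cannot be reduced selectively beside an enone, so both carbonyl groups of 8 are reduced to diol 9 and both hydroxyl groups are reoxidised.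

**Carbon chain (8 ⇐ 6 + 7, 6 ⇐ 4 + 5, 4 ⇐ 3 ⇐ 1 + 2).** C8–C9 is made by acyl substitution on Weinreb amide 6 with 7, C1–C10 by alkylation of the enolate of 5 with iodide 4, and C3–C4 by alkylation of the enolate of 1 with 2.

## Alternatives that were turned down

**Alternative 1:** The O–C13 and C9–C10 bonds are cut together, leading to the monocyclic keto epoxide A1: a 2,6,6-trimethylcyclohexene (ring A with a C5=C10 alkene) whose chain carries the C8 methyl group, the C9 ketone and a 2,2-disubstituted oxirane at C13.
- Forward key step: a boron Lewis acid makes the ketone oxygen open the oxirane at C13; the five-membered oxocarbenium ion is captured at C9 by C10 of the tetrasubstituted alkene, and loss of a C6 proton leaves the tricyclic 5-ene A2.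
- For: ring B, the tetrahydrofuran and both fully substituted carbons (C9, C10) form in one step from a precursor assembled from simple terpenoid pieces, and C13 comes from a reagent-controlled oxirane. On step count to the tricyclic core this plan is clearly stronger than the chosen one.
- Against: the facial outcome at C9 and C10 depends only on C8, which is epimerisable next to a Lewis-acid-bound ketone, and on the distant C13. Joining a tetrasubstituted alkene to a ketone-derived oxocarbenium ion to make two adjacent quaternary centres is sterically severe, so oxirane rearrangement and 1,2-shifts from the C5 cation are likely to compete. A2 still lacks C5 and C6: hydroboration of the 5-ene from the open α-face would give the trans fusion but the 6α-alcohol, which then needs an oxidation and reduction to invert.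
- Comparison: the chosen route spends more steps on its precursor, but sets C5, C10 and the C6 oxygen equivalent in the bicyclization with no later correction in ring B.

**Alternative 2:** C1–C10 and C4–C5 are cut, so that ring A is built on 2,6-dimethyl-1,4-benzoquinone A3 with 2-(triisopropylsilyloxy)-4-methylpenta-1,3-diene A4.
- Forward key step: a chiral oxazaborolidinium Lewis acid catalyses the Diels–Alder reaction at one methyl-bearing double bond of A3 to give the cis-fused ene-dione A5.
- For: catalytic enantioselective quinone Diels–Alder reactions are well established, so this key step has closer precedent than the chosen one. It also reaches a decalin with both ring B oxygens and the quaternary C10 in a single step from two simple components, where the chosen route needs eight steps to its precursor.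
- Against: the diene terminus C4 is gem-dimethyl, which disfavours the s-cis conformer and forces a bond between a quaternary carbon and C5 next to quaternary C10. A5 then needs epimerisation at C5 to the trans fusion, removal of the superfluous C2 oxygen, reduction of the C7=C8 alkene with control of the 8α-methyl group, and differentiation of two similar ring B carbonyl groups.
- Comparison: the chosen bicyclization gives the trans fusion directly, carries no atom that must be excised, and delivers C6 and C9 already differentiated (nitro versus ketone).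

**Alternative 3:** The C12–C13 bond is cut, leading to the primary iodide A6, in which the 9α-oxygen is bound to C13 of a tetronate.
- Forward key step: a tin hydride generates the C12 radical, which adds 5-exo to the oxygen-bearing β-carbon of the tetronate and closes the tetrahydrofuran, giving the spiro lactone A7 (6β-acetoxy-9,13-epoxylabdan-16,15-olide).
- For: radical additions to β-alkoxy acrylate units under neutral conditions are reliable, and A7 is only a reduction and a dehydration from the target, so the end game is shorter than the chosen one.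
- Against: it requires attaching a tetronate to the very hindered tertiary 9α-alcohol. C13 would be set only by the small difference between the C8 and C10 flanks of C9. The lactone would have to be reduced beside the acetate. It also leaves the real problem, the C5/C6/C9/C10 array of the decalin, unsolved.
- Comparison: the chosen route sets C13 by reagent-controlled epoxidation followed by a stereospecific inversion, and its key step builds the decalin core.

Key step: step 9

Of the pseudoenantiomeric cinchona amines 9-amino-9-deoxy-epi-quinine and 9-amino-9-deoxy-epi-quinidine, whichever gives the (10S) series is used in step 9.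

## Route

Step 1
Reactants: 1 methyl isobutyrate; 2 1-bromo-3-chloropropane
Product: 3 methyl 5-chloro-2,2-dimethylpentanoate
Conditions: LiN(iPr)2, THF, −78 °C; then 2, −78 °C → rt
Reagents that add atoms: none
Why: Ester enolate alkylation; bromide is displaced in preference to chloride, and the quaternary C4 that forms has no α-hydrogen left, so no second alkylation can occur.

Step 2
Reactants: 3 methyl 5-chloro-2,2-dimethylpentanoate
Product: 4 methyl 5-iodo-2,2-dimethylpentanoate
Conditions: NaI, acetone, reflux
Reagents that add atoms: sodium iodide, [Na+].[I-]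
Why: Finkelstein exchange driven by precipitation of NaCl; the iodide is needed for the slower amide enolate alkylation that follows.

Step 3
Reactants: 5 N-methoxy-N-methylpropanamide; 4 methyl 5-iodo-2,2-dimethylpentanoate
Product: 6 methyl 7-[methoxy(methyl)amino]-2,2,6-trimethyl-7-oxoheptanoate (racemic)
Conditions: LiN(iPr)2, THF, −78 °C; then 4, DMPU, −78 → −20 °C
Reagents that add atoms: none
Why: Amide enolate alkylation with a primary iodide forms C1–C10; the α,α-disubstituted methyl ester is too hindered to be attacked, and the new C10 stereocentre may be racemic because it is later enolised.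

Step 4
Reactants: 6 methyl 7-[methoxy(methyl)amino]-2,2,6-trimethyl-7-oxoheptanoate; 7 isopropenylmagnesium bromide
Product: 8 methyl 2,2,6,8-tetramethyl-7-oxonon-8-enoate (racemic)
Conditions: THF, 0 °C; then cold 1 M HCl
Reagents that add atoms: none
Why: Weinreb ketone synthesis; the chelated tetrahedral adduct prevents over-addition and the neopentyl-type ester does not react at 0 °C, while the acidic quench keeps the liberated amine from adding to the enone.

Step 5
Reactants: 8 methyl 2,2,6,8-tetramethyl-7-oxonon-8-enoate
Product: 9 2,2,6,8-tetramethylnon-8-ene-1,7-diol (mixture of diastereomers)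
Conditions: iBu2AlH (5 equiv), CH2Cl2, −78 → 0 °C; aq. KNaC4H4O6
Reagents that add atoms: none
Why: Hydride reduction of the ester to the primary alcohol and 1,2-reduction of the enone; reducing both avoids an unworkable ester-versus-ketone selectivity, and the carbinol configuration is irrelevant.

Step 6
Reactants: 9 2,2,6,8-tetramethylnon-8-ene-1,7-diol
Product: 10 2,2,6,8-tetramethyl-7-oxonon-8-enal (racemic)
Conditions: Dess–Martin periodinane (2.5 equiv), NaHCO3, CH2Cl2, 0 °C → rt
Reagents that add atoms: none
Why: Dess–Martin oxidation of both hydroxyl groups under buffered neutral conditions gives the aldehyde (C5) and regenerates the isopropenyl ketone without conjugate addition or aldol side reactions.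

Step 7
Reactants: 10 2,2,6,8-tetramethyl-7-oxonon-8-enal; 11 nitromethane
Product: 12 9-hydroxy-2,4,8,8-tetramethyl-10-nitrodec-1-en-3-one (mixture of diastereomers)
Conditions: 11 (10 equiv), 1,1,3,3-tetramethylguanidine (10 mol%), THF, 0 °C
Reagents that add atoms: none
Why: Henry (nitroaldol) reaction forms C5–C6; the aldehyde has no α-hydrogen and can only act as acceptor, and 1,2-addition to it should be much faster than conjugate addition to the α-branched enone under catalytic base.

Step 8
Reactants: 12 9-hydroxy-2,4,8,8-tetramethyl-10-nitrodec-1-en-3-one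
Product: 13 (9E)-2,4,8,8-tetramethyl-10-nitrodeca-1,9-dien-3-one (racemic at labdane C10)
Conditions: MsCl, Et3N, CH2Cl2, −20 → 0 °C
Reagents that add atoms: none
Why: Mesylation and E1cB elimination give the thermodynamically preferred (E)-nitroalkene; quaternary C4 leaves no γ-hydrogen, so the double bond cannot move out of conjugation.

Step 9
Reactants: 13 (9E)-2,4,8,8-tetramethyl-10-nitrodeca-1,9-dien-3-one
Product: 16 (5S,6S,8R,10S)-6α-nitro-4,4,8α,10-tetramethyl-trans-decal-9-one, via catalyst-bound 2-aminodiene 14 (not isolated), via iminium nitronate 15 (not isolated)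
Conditions: 9-amino-9-deoxy-epi-quinine or 9-amino-9-deoxy-epi-quinidine (20 mol%, pseudoenantiomer giving the drawn configuration), 2-fluorobenzoic acid (40 mol%), toluene, 40 °C
Reagents that add atoms: none
Why: Proposed new method: the primary amine condenses with the C9 ketone and, because C10 is the only enolisable position, the iminium ion can tautomerise in one direction only, to the cross-conjugated 2-aminodiene 14 (C7=C8–C9(N)=C10); C10 then adds to C5 of the tethered nitroalkene (6-exo-trig, ring A) to give iminium nitronate 15, the nitronate carbon C6 adds to C7 of the unsaturated iminium ion (6-endo-trig, ring B), and hydrolysis releases 16 and the amine, the two additions possibly merging into one asynchronous [4+2] transition state. The closest known reaction types are the amine-catalysed formal [4+2] (double Michael) reaction of enones with nitroalkenes, which has not been shown intramolecularly with formation of a quaternary carbon, and the thermal Diels–Alder reaction of 2-silyloxydienes with nitroalkenes. C10 is set by the catalyst: the protonated quinuclidine is expected to hold the nitro group while the quinoline shields one face of the aminodiene, so C5 bonds to the open face. C5 follows from a chair-like folding of the C1–C4 tether with the (E)-nitroalkene pseudo-equatorial, which puts H5 anti to the C10 methyl group (trans fusion) and is helped by the gem-dimethyl group on C4. C6 and C8 remain epimerisable under the conditions (nitronate and enamine) and should settle with nitro and methyl equatorial (6α, 8α). The step needs facial control at C10 and a trans fusion; the racemic C10 of 13 is erased in 14, the nitroalkene is a strong acceptor, and the lack of γ-hydrogens excludes side reactions from that end.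

Step 10
Reactants: 16 (5S,6S,8R,10S)-6α-nitro-4,4,8α,10-tetramethyl-trans-decal-9-one
Product: 18 (5S,8R,10S)-4,4,8α,10-tetramethyl-trans-decalin-6,9-dione, via sodium nitronate 17 (not isolated)
Conditions: NaOMe, MeOH, 0 °C; then KHSO5 (as 2KHSO5·KHSO4·K2SO4), Na2HPO4, H2O/MeOH, 0 °C → rt
Reagents that add atoms: potassium peroxymonosulfate, [K+].[O-]S(=O)(=O)OO
Why: Oxidative Nef reaction; the nitro group is far more acidic than the hindered ketone, so only the nitronate forms and is cleaved to the C6 ketone, which suits a hindered secondary nitro group better than acid hydrolysis. C5 and C8 are epimerisable here and should stay at the more stable trans-fused, equatorial-methyl arrangement.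

Step 11
Reactants: 18 (5S,8R,10S)-4,4,8α,10-tetramethyl-trans-decalin-6,9-dione
Product: 19 (5S,6R,8R,10S)-6β-hydroxy-4,4,8α,10-tetramethyl-trans-decal-9-one
Conditions: NaBH4, MeOH/CH2Cl2, −40 → −20 °C
Reagents that add atoms: none
Why: Chemoselective borohydride reduction; C9 is shielded by quaternary C10 and the C8 methine while C6 has a free methylene neighbour, and the β-face of C6 is blocked by the syn-axial C10 and 4β methyl groups, so hydride enters from the α-face and gives the axial 6β-alcohol.

Step 12
Reactants: 19 (5S,6R,8R,10S)-6β-hydroxy-4,4,8α,10-tetramethyl-trans-decal-9-one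
Product: 20 (5S,6R,8R,10S)-6β-(triethylsilyloxy)-4,4,8α,10-tetramethyl-trans-decal-9-one
Conditions: Et3SiOTf, 2,6-lutidine, CH2Cl2, −78 → 0 °C
Reagents that add atoms: triethylsilyl trifluoromethanesulfonate, CC[Si](CC)(CC)OS(=O)(=O)C(F)(F)F
Why: Silylation of a hindered axial alcohol with a silyl triflate; 2,6-lutidine at low temperature should not enolise the hindered ketone, and the triethylsilyl ether withstands the ylide, peracid, organolithium and mild acid ahead while remaining removable by fluoride.

Step 13
Reactants: 20 (5S,6R,8R,10S)-6β-(triethylsilyloxy)-4,4,8α,10-tetramethyl-trans-decal-9-one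
Product: 21 (5S,6R,8R,10S)-9-methylene-6β-(triethylsilyloxy)-4,4,8α,10-tetramethyl-trans-decalin
Conditions: Ph3PCH3Br, KOtBu, toluene, 90 °C
Reagents that add atoms: methyltriphenylphosphonium bromide, C[P+](c1ccccc1)(c1ccccc1)c1ccccc1.[Br-]
Why: Wittig methylenation under the forcing conditions used for hindered ketones installs C11; base cannot damage C8 because the equatorial 8α-methyl epimer is strongly preferred (the 8β epimer would be syn-diaxial to the C10 methyl and C6 silyloxy groups).

Step 14
Reactants: 21 (5S,6R,8R,10S)-9-methylene-6β-(triethylsilyloxy)-4,4,8α,10-tetramethyl-trans-decalin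
Product: 22 (5S,6R,8R,9R,10S)-9α,11-epoxy-9-methyl-type spiro-oxirane: 6β-(triethylsilyloxy)-4,4,8α,10-tetramethyl-trans-decalin-9-spiro-2'-oxirane with oxygen on the α-face
Conditions: mCPBA, NaHCO3, CH2Cl2, 0 °C
Reagents that add atoms: 3-chloroperoxybenzoic acid, OOC(=O)c1cccc(Cl)c1
Why: Prilezhaev epoxidation; the peracid approaches the exocyclic alkene along the axial α-direction, past hydrogen atoms only, because the β-face is screened by the adjacent axial C10 methyl group, which sets C9 with oxygen α and C11 β. The buffer suppresses acid-induced rearrangement of the oxirane.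

Step 15
Reactants: 22 spiro-oxirane (9α-O); 23 2-methylprop-2-en-1-ol
Product: 24 (5S,6R,8R,9R,10S)-6β-(triethylsilyloxy)-15-norlabd-13(16)-ene-9α,14-diol
Conditions: 23, n-BuLi (2 equiv), TMEDA, Et2O, 0 °C → rt; then 22, THF, −20 °C → rt; then H2O
Reagents that add atoms: none
Why: Epoxide opening by the allylic dianion of 23 at the oxirane CH2 (C11) forms C11–C12 and leaves the 9α-alkoxide untouched, so C9 keeps its configuration and the whole 2-(hydroxymethyl)allyl unit arrives in one step.

Step 16
Reactants: 24 (5S,6R,8R,9R,10S)-6β-(triethylsilyloxy)-15-norlabd-13(16)-ene-9α,14-diol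
Product: 25 (13S)-13,16-epoxy-6β-(triethylsilyloxy)-15-norlabdane-9α,14-diol
Conditions: Ti(OiPr)4 (10 mol%), L-(+)-diethyl tartrate (12 mol%), t-BuOOH, 4 Å MS, CH2Cl2, −20 °C
Reagents that add atoms: tert-butyl hydroperoxide, CC(C)(C)OO
Why: Sharpless asymmetric epoxidation of a 2-substituted allylic alcohol; L-(+)-tartrate delivers oxygen to the face that gives the (13S)-oxirane (the facial sense that gives (2S,3S)-epoxy alcohols from (E)-allylic alcohols), which supplies the reagent control that remote C13 needs. Catalytic titanium at low temperature is chosen so that the tertiary 9-hydroxyl does not open the oxirane prematurely.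

Step 17
Reactants: 25 (13S)-13,16-epoxy-6β-(triethylsilyloxy)-15-norlabdane-9α,14-diol
Product: 26 (13R)-13,16-epoxy-9α-hydroxy-6β-(triethylsilyloxy)-15-norlabdan-14-al
Conditions: Dess–Martin periodinane, NaHCO3, CH2Cl2, 0 °C
Reagents that add atoms: none
Why: Dess–Martin oxidation of the primary alcohol only (the 9-hydroxyl is tertiary); the α-carbon is quaternary, so the epoxy aldehyde cannot epimerise, and the descriptor changes only through the priority rules.

Step 18
Reactants: 26 (13R)-13,16-epoxy-9α-hydroxy-6β-(triethylsilyloxy)-15-norlabdan-14-al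
Product: 27 (13S)-13,16-epoxy-6β-(triethylsilyloxy)labd-14-yn-9α-ol
Conditions: dimethyl (1-diazo-2-oxopropyl)phosphonate, K2CO3, MeOH, 0 °C → rt
Reagents that add atoms: dimethyl (1-diazo-2-oxopropyl)phosphonate, COP(=O)(OC)C(=[N+]=[N-])C(C)=O
Why: Ohira–Bestmann (Seyferth–Gilbert) homologation adds C15 and turns the aldehyde arm into an ethynyl group under mild carbonate conditions that leave the oxirane and the silyl ether alone; the two arms on C13 are now different.

Step 19
Reactants: 27 (13S)-13,16-epoxy-6β-(triethylsilyloxy)labd-14-yn-9α-ol
Product: 28 (13R)-9α,13-epoxy-6β-(triethylsilyloxy)labd-14-yn-16-ol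
Conditions: (+)-camphor-10-sulfonic acid (10 mol%), CH2Cl2, 0 °C
Reagents that add atoms: none
Why: Acid-catalysed intramolecular epoxide opening (5-exo-tet) by the 9α-hydroxyl at the tertiary oxirane carbon; backside attack inverts C13 to (13R) and frees the C16 hydroxymethyl group. The inductively withdrawing ethynyl group should make C13 no more prone to ionisation than a trialkyl oxirane carbon, and acid disfavours the 6-endo attack at C16.

Step 20
Reactants: 28 (13R)-9α,13-epoxy-6β-(triethylsilyloxy)labd-14-yn-16-ol
Product: 29 (13R)-9α,13:15,16-diepoxy-6β-(triethylsilyloxy)labd-14-ene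
Conditions: Mo(CO)6 (30 mol%), Et3N, Et2O, hν (350 nm), rt
Reagents that add atoms: none
Why: Endo cycloisomerisation of a homopropargylic alcohol through a molybdenum vinylidene: the C16 hydroxyl attacks the electrophilic C15 and amine-mediated proton transfer releases the 2,3-dihydrofuran; the basic medium protects the acid-labile enol ether and no stereocentre is touched.

Step 21
Reactants: 29 (13R)-9α,13:15,16-diepoxy-6β-(triethylsilyloxy)labd-14-ene
Product: 30 (13R)-9α,13:15,16-diepoxylabd-14-en-6β-ol
Conditions: Bu4NF, THF, 40 °C
Reagents that add atoms: none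
Why: Fluoride cleavage of the triethylsilyl ether under basic conditions that the spiro enol ether tolerates.

Step 22
Reactants: 30 (13R)-9α,13:15,16-diepoxylabd-14-en-6β-ol
Product: 31 (5S,6R,8R,9R,10S,13R)-9α,13:15,16-diepoxylabd-14-en-6β-yl acetate (target)
Conditions: Ac2O, DMAP, pyridine, 40 °C
Reagents that add atoms: acetic anhydride, CC(=O)OC(C)=O
Why: DMAP-catalysed acylation of the only hydroxyl group; the hindered axial alcohol needs the nucleophilic catalyst and gentle warming, and pyridine buffers the acetic acid so the enol ether is not exposed to acid.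

## Compound list

1 | methyl isobutyrate | COC(=O)C(C)C | starting material
2 | 1-bromo-3-chloropropane | ClCCCBr | starting material
3 | methyl 5-chloro-2,2-dimethylpentanoate | COC(=O)C(C)(C)CCCCl | intermediate
4 | methyl 5-iodo-2,2-dimethylpentanoate | COC(=O)C(C)(C)CCCI | intermediate
5 | N-methoxy-N-methylpropanamide | CCC(=O)N(C)OC | starting material
6 | methyl 7-[methoxy(methyl)amino]-2,2,6-trimethyl-7-oxoheptanoate (racemic) | COC(=O)C(C)(C)CCCC(C)C(=O)N(C)OC | intermediate
7 | isopropenylmagnesium bromide | CC(=C)[Mg]Br | starting material
8 | methyl 2,2,6,8-tetramethyl-7-oxonon-8-enoate (racemic) | COC(=O)C(C)(C)CCCC(C)C(=O)C(C)=C | intermediate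
9 | 2,2,6,8-tetramethylnon-8-ene-1,7-diol (diastereomer mixture) | OCC(C)(C)CCCC(C)C(O)C(C)=C | intermediate
10 | 2,2,6,8-tetramethyl-7-oxonon-8-enal (racemic) | O=CC(C)(C)CCCC(C)C(=O)C(C)=C | intermediate
11 | nitromethane | C[N+](=O)[O-] | starting material
12 | 9-hydroxy-2,4,8,8-tetramethyl-10-nitrodec-1-en-3-one (diastereomer mixture) | [O-][N+](=O)CC(O)C(C)(C)CCCC(C)C(=O)C(C)=C | intermediate
13 | (9E)-2,4,8,8-tetramethyl-10-nitrodeca-1,9-dien-3-one (racemic) | O=[N+]([O-])/C=C/C(C)(C)CCCC(C)C(=O)C(C)=C | intermediate
14 | 2-aminodiene from 13 and the cinchona amine (C7=C8–C9(N)=C10; catalyst stereocentres left unspecified in the SMILES of 14 and 15) | C=C(C)C(NC(C1CC2CCN1CC2C=C)c1ccnc2ccc(OC)cc12)=C(C)CCCC(C)(C)/C=C/[N+](=O)[O-] | intermediate (not isolated)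
15 | iminium nitronate after the first Michael addition (ring A closed, C5–C10 formed) | C=C(C)C(=[NH+]C(C2CC3CCN2CC3C=C)c2ccnc3ccc(OC)cc23)[C@@]1(C)CCCC(C)(C)[C@@H]1C=[N+]([O-])[O-] | intermediate (not isolated)
16 | (5S,6S,8R,10S)-6α-nitro-4,4,8α,10-tetramethyl-trans-decal-9-one [(2R,4S,4aS,8aS)-2,5,5,8a-tetramethyl-4-nitrooctahydronaphthalen-1(2H)-one] | [O-][N+](=O)[C@H]1C[C@@H](C)C(=O)[C@@]2(C)CCCC(C)(C)[C@H]12 | intermediate
17 | sodium nitronate of 16 | [Na+].[O-][N+]([O-])=C1C[C@@H](C)C(=O)[C@@]2(C)CCCC(C)(C)[C@H]12 | intermediate (not isolated)
18 | (5S,8R,10S)-4,4,8α,10-tetramethyl-trans-decalin-6,9-dione | O=C1C[C@@H](C)C(=O)[C@@]2(C)CCCC(C)(C)[C@H]12 | intermediate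
19 | (5S,6R,8R,10S)-6β-hydroxy-4,4,8α,10-tetramethyl-trans-decal-9-one | O[C@@H]1C[C@@H](C)C(=O)[C@@]2(C)CCCC(C)(C)[C@H]12 | intermediate
20 | (5S,6R,8R,10S)-6β-(triethylsilyloxy)-4,4,8α,10-tetramethyl-trans-decal-9-one | CC[Si](CC)(CC)O[C@@H]1C[C@@H](C)C(=O)[C@@]2(C)CCCC(C)(C)[C@H]12 | intermediate
21 | (5S,6R,8R,10S)-9-methylene-6β-(triethylsilyloxy)-4,4,8α,10-tetramethyl-trans-decalin | CC[Si](CC)(CC)O[C@@H]1C[C@@H](C)C(=C)[C@@]2(C)CCCC(C)(C)[C@H]12 | intermediate
22 | (5S,6R,8R,9R,10S)-9α,11-epoxide of 21 (spiro-oxirane, oxygen α, C11 β) | CC[Si](CC)(CC)O[C@@H]1C[C@@H](C)[C@]3(CO3)[C@@]2(C)CCCC(C)(C)[C@H]12 | intermediate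
23 | 2-methylprop-2-en-1-ol | CC(=C)CO | starting material
24 | (5S,6R,8R,9R,10S)-6β-(triethylsilyloxy)-15-norlabd-13(16)-ene-9α,14-diol | CC[Si](CC)(CC)O[C@@H]1C[C@@H](C)[C@](O)(CCC(=C)CO)[C@@]2(C)CCCC(C)(C)[C@H]12 | intermediate
25 | (13S)-13,16-epoxy-6β-(triethylsilyloxy)-15-norlabdane-9α,14-diol | CC[Si](CC)(CC)O[C@@H]1C[C@@H](C)[C@](O)(CC[C@]3(CO)CO3)[C@@]2(C)CCCC(C)(C)[C@H]12 | intermediate
26 | (13R)-13,16-epoxy-9α-hydroxy-6β-(triethylsilyloxy)-15-norlabdan-14-al | CC[Si](CC)(CC)O[C@@H]1C[C@@H](C)[C@](O)(CC[C@]3(C=O)CO3)[C@@]2(C)CCCC(C)(C)[C@H]12 | intermediate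
27 | (13S)-13,16-epoxy-6β-(triethylsilyloxy)labd-14-yn-9α-ol | CC[Si](CC)(CC)O[C@@H]1C[C@@H](C)[C@](O)(CC[C@]3(C#C)CO3)[C@@]2(C)CCCC(C)(C)[C@H]12 | intermediate
28 | (13R)-9α,13-epoxy-6β-(triethylsilyloxy)labd-14-yn-16-ol | CC[Si](CC)(CC)O[C@@H]1C[C@@H](C)[C@]2(CC[C@@](C#C)(CO)O2)[C@@]2(C)CCCC(C)(C)[C@H]12 | intermediate
29 | (13R)-9α,13:15,16-diepoxy-6β-(triethylsilyloxy)labd-14-ene | CC[Si](CC)(CC)O[C@@H]1C[C@@H](C)[C@]2(CC[C@]3(C=COC3)O2)[C@@]2(C)CCCC(C)(C)[C@H]12 | intermediate
30 | (13R)-9α,13:15,16-diepoxylabd-14-en-6β-ol | O[C@@H]1C[C@@H](C)[C@]2(CC[C@]3(C=COC3)O2)[C@@]2(C)CCCC(C)(C)[C@H]12 | intermediate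
31 | (5S,6R,8R,9R,10S,13R)-9α,13:15,16-diepoxylabd-14-en-6β-yl acetate | CC(=O)O[C@@H]1C[C@@H](C)[C@]2(CC[C@]3(C=COC3)O2)[C@@]2(C)CCCC(C)(C)[C@H]12 | target

## Step count and least certain steps

Total: 22 steps. Longest linear sequence: 22 steps (from methyl isobutyrate 1; the route is fully linear, with 2, 5, 7, 11 and 23 added as commercial reagents).

**Step 9 (key step).** The most likely failure is slow or absent condensation of the amine with a ketone that is branched on both sides, so that the 2-aminodiene never builds up and the nitroalkene is instead consumed by reversible amine addition or oligomerisation. The second risk is insufficient facial discrimination at C10, since the catalyst has to control a tetrasubstituted enamine carbon. The fallback uses the known thermal Diels–Alder reactivity of 2-silyloxydienes toward nitroalkenes. It sets out from 13, which is O-silylated with tert-butyldimethylsilyl triflate and triethylamine to the 2-silyloxydiene F1. Heating F1 in toluene should close both rings to the racemic bicyclic silyl enol ether F2. Mild aqueous acid hydrolysis gives the racemic nitro ketone F3, and preparative chromatography on a chiral stationary phase returns to the route at 16.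

**Step 7.** Conjugate addition of the nitronate to the isopropenyl ketone may compete with the nitroaldol addition to the hindered neopentyl aldehyde. The fallback performs the nitroaldol before any enone exists. It sets out from diol 9, whose primary hydroxyl is oxidised selectively (nitroxyl radical with PhI(OAc)2) to 7-hydroxy-2,2,6,8-tetramethylnon-8-enal F4. Nitroaldol addition of 11 gives 2,4,8,8-tetramethyl-10-nitrodec-1-ene-3,9-diol F5, and MnO2 oxidises only the allylic alcohol, which returns to the route at 12.

**Step 15.** Substitution at C11 is a neopentyl-type displacement beside two crowded carbons; the strongly basic dianion may instead deprotonate C8 and isomerise the oxirane to an allylic alcohol, or simply fail to react. The fallback reverses the polarity at C11. It sets out from 22, which is opened with sodium thiophenolate (a small, weakly basic nucleophile) to the 9α-hydroxy 11-phenyl sulfide F6. Oxidation with mCPBA gives the sulfone F7. Its dianion (n-BuLi, 2 equiv) is alkylated at C11 with {[2-(bromomethyl)prop-2-en-1-yl]oxy}trimethylsilane to give the C11-alkylated sulfone F8. Reductive desulfonylation with Na(Hg) in buffered methanol, which also removes the trimethylsilyl group, returns to the route at 24.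

**Step 19.** Partial ionisation of the tertiary propargylic oxirane carbon would erode the configuration of C13, and any ring closure already during step 16 would give two identical hydroxymethyl arms and erase it altogether. The fallback closes the ring at an ordinary trialkyl oxirane whose arms are differentiated by a protecting group; because the roles of the two arms are exchanged, the enantiomeric tartrate is needed. It sets out from 24, which is epoxidised with D-(−)-diethyl tartrate to the (13R)-epoxy alcohol F9. The primary hydroxyl is silylated (tert-butyldiphenylsilyl chloride, imidazole) to F10. Acid-catalysed 5-exo closure gives the spiro ether F11, which carries a silyloxymethyl arm (future C16) and a free hydroxymethyl arm (future C14). Dess–Martin oxidation gives aldehyde F12 and Ohira–Bestmann homologation gives alkyne F13. Bu4NF removes both silyl groups to the diol F14, and the molybdenum-catalysed cycloisomerisation of step 20 returns to the route at 30.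

**Step 20.** The vinylidene may form poorly beside the quaternary, oxygen-bearing propargylic carbon, or the catalyst may be sequestered, leaving the alkynol unchanged. The fallback reaches the enol ether by hydration and dehydration instead. It sets out from 28, whose terminal alkyne is hydroborated with dicyclohexylborane and oxidised (NaBO3) to the aldehyde, which closes onto the C16 hydroxyl as the lactol F15. Dehydration with MsCl and Et3N returns to the route at 29.

## Further compounds

F1 | step 9 | (9E)-3-(tert-butyldimethylsilyloxy)-2,4,8,8-tetramethyl-10-nitrodeca-1,3,9-triene (3E/3Z mixture) | C=C(C)C(O[Si](C)(C)C(C)(C)C)=C(C)CCCC(C)(C)/C=C/[N+](=O)[O-]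
F2 | step 9 | racemic trans-fused 6α-nitro-9-(tert-butyldimethylsilyloxy)-4,4,8,10-tetramethyl-decal-8-ene (relative configuration drawn) | [O-][N+](=O)[C@H]1CC(C)=C(O[Si](C)(C)C(C)(C)C)[C@@]2(C)CCCC(C)(C)[C@H]12
F3 | step 9 | racemic 6α-nitro-4,4,8α,10-tetramethyl-trans-decal-9-one (racemate of 16; relative configuration drawn) | [O-][N+](=O)[C@H]1C[C@@H](C)C(=O)[C@@]2(C)CCCC(C)(C)[C@H]12
F4 | step 7 | 7-hydroxy-2,2,6,8-tetramethylnon-8-enal | O=CC(C)(C)CCCC(C)C(O)C(C)=C
F5 | step 7 | 2,4,8,8-tetramethyl-10-nitrodec-1-ene-3,9-diol | [O-][N+](=O)CC(O)C(C)(C)CCCC(C)C(O)C(C)=C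
F6 | step 15 | 9α-hydroxy-11-(phenylthio) compound from 22 (6β-triethylsilyloxy) | CC[Si](CC)(CC)O[C@@H]1C[C@@H](C)[C@](O)(CSc3ccccc3)[C@@]2(C)CCCC(C)(C)[C@H]12
F7 | step 15 | 9α-hydroxy-11-(phenylsulfonyl) compound | CC[Si](CC)(CC)O[C@@H]1C[C@@H](C)[C@](O)(CS(=O)(=O)c3ccccc3)[C@@]2(C)CCCC(C)(C)[C@H]12
F8 | step 15 | 11-(phenylsulfonyl)-14-(trimethylsilyloxy)-6β-(triethylsilyloxy)-15-norlabd-13(16)-en-9α-ol (C11 epimers) | CC[Si](CC)(CC)O[C@@H]1C[C@@H](C)[C@](O)(C(CC(=C)CO[Si](C)(C)C)S(=O)(=O)c3ccccc3)[C@@]2(C)CCCC(C)(C)[C@H]12
F9 | step 19 | (13R)-13,16-epoxy-6β-(triethylsilyloxy)-15-norlabdane-9α,14-diol (C13 epimer of 25) | CC[Si](CC)(CC)O[C@@H]1C[C@@H](C)[C@](O)(CC[C@@]3(CO)CO3)[C@@]2(C)CCCC(C)(C)[C@H]12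
F10 | step 19 | tert-butyldiphenylsilyl ether of F9 at the primary hydroxyl | CC[Si](CC)(CC)O[C@@H]1C[C@@H](C)[C@](O)(CC[C@@]3(CO[Si](c4ccccc4)(c4ccccc4)C(C)(C)C)CO3)[C@@]2(C)CCCC(C)(C)[C@H]12
F11 | step 19 | 9α,13-epoxy spiro ether with C13 bearing CH2OSi(t-Bu)Ph2 (future C16) and CH2OH (future C14), 6β-triethylsilyloxy | CC[Si](CC)(CC)O[C@@H]1C[C@@H](C)[C@]2(CC[C@](CO[Si](c3ccccc3)(c3ccccc3)C(C)(C)C)(CO)O2)[C@@]2(C)CCCC(C)(C)[C@H]12
F12 | step 19 | aldehyde from F11 (C14 formyl) | CC[Si](CC)(CC)O[C@@H]1C[C@@H](C)[C@]2(CC[C@](CO[Si](c3ccccc3)(c3ccccc3)C(C)(C)C)(C=O)O2)[C@@]2(C)CCCC(C)(C)[C@H]12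
F13 | step 19 | (13R)-9α,13-epoxy-16-(tert-butyldiphenylsilyloxy)-6β-(triethylsilyloxy)labd-14-yne | CC[Si](CC)(CC)O[C@@H]1C[C@@H](C)[C@]2(CC[C@](CO[Si](c3ccccc3)(c3ccccc3)C(C)(C)C)(C#C)O2)[C@@]2(C)CCCC(C)(C)[C@H]12
F14 | step 19 | (13R)-9α,13-epoxylabd-14-yne-6β,16-diol | O[C@@H]1C[C@@H](C)[C@]2(CC[C@](CO)(C#C)O2)[C@@]2(C)CCCC(C)(C)[C@H]12
F15 | step 20 | (13R)-9α,13:15,16-diepoxy-6β-(triethylsilyloxy)labdan-15-ol (lactol, C15 epimers) | CC[Si](CC)(CC)O[C@@H]1C[C@@H](C)[C@]2(CC[C@]3(CC(O)OC3)O2)[C@@]2(C)CCCC(C)(C)[C@H]12
A1 | alternative 1 | (4R)-1-[(2S)-2-({[tert-butyl(diphenyl)silyl]oxy}methyl)oxiran-2-yl]-4-methyl-6-(2,6,6-trimethylcyclohex-1-en-1-yl)hexan-3-one | CC1=C(CC[C@@H](C)C(=O)CC[C@@]2(CO[Si](c3ccccc3)(c3ccccc3)C(C)(C)C)CO2)C(C)(C)CCC1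
A2 | alternative 1 | tricyclic 9α,13-epoxy 5-ene with C13 bearing CH2OSi(t-Bu)Ph2 and CH2OH | C1C[C@@H](C)[C@]2(CC[C@](CO[Si](c3ccccc3)(c3ccccc3)C(C)(C)C)(CO)O2)[C@@]2(C)CCCC(C)(C)C=12
A3 | alternative 2 | 2,6-dimethyl-1,4-benzoquinone | CC1=CC(=O)C=C(C)C1=O
A4 | alternative 2 | 2-(triisopropylsilyloxy)-4-methylpenta-1,3-diene | CC(C)=CC(=C)O[Si](C(C)C)(C(C)C)C(C)C
A5 | alternative 2 | cis-fused 4,4,8,10-tetramethyl ene-dione with C2 triisopropylsilyl enol ether | O=C1C=C(C)C(=O)[C@@]2(C)CC(O[Si](C(C)C)(C(C)C)C(C)C)=CC(C)(C)[C@@H]12
A6 | alternative 3 | 6β-acetoxy-9α-[(5-oxo-2,5-dihydrofuran-3-yl)oxy] decalin bearing a 2-iodoethyl group (C11–C12) on C9 | CC(=O)O[C@@H]1C[C@@H](C)[C@@](CCI)(OC3=CC(=O)OC3)[C@@]2(C)CCCC(C)(C)[C@H]12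
A7 | alternative 3 | 6β-acetoxy-9α,13-epoxylabdan-16,15-olide | CC(=O)O[C@@H]1C[C@@H](C)[C@]2(CC[C@]3(CC(=O)OC3)O2)[C@@]2(C)CCCC(C)(C)[C@H]12
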